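The constants come from no measurement; what happens was integrated by code.

First product is made from substrate and reagent, and it is lost to side product, to double product and to its isomer, so its end amount has to be read from a balance.

| flask | substrate | reagent | time |
|---|---|---|---|
| summer | 0.050 M | 0.0120 M | 25 min |
| midnight | 0.050 M | 0.0300 M | 25 min |
| spring | 0.050 M | 0.100 M | 25 min |
| noon | 0.050 M | 0.300 M | 25 min |
| autumn | 0.050 M | 1.00 M | 25 min |

    reagent + tris adduct → tetra adduct (k1 = 0.00253 /M/s)
    first product ⇌ isomer of the product (K2 = 0.81, k2 = 3.36 × 10⁻⁴ /s)
    reagent + double product → tris adduct (k3 = 0.00187 /M/s)
    substrate + reagent → first product (k4 = 0.0205 /M/s)
    substrate + first product → side product (k5 = 0.0369 /M/s)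
    reagent + first product → double product (k6 = 0.00843 /M/s)

- amount of first product at the end, in percent of the substrate charged for summer, midnight, spring, noon, autumn, in this order
- the shape of the row from first to last (rises, then falls / falls all the way / falls, then rises / hardly changes / rises all the way)

- percent here means substrate units held: one side product counts as two
- "hardly changes" means that all values lie within two and a half points (for a concentration: within two and a half percent of the largest)
- run time (summer): 25 min

Solve two extreme versions of the flask.

In the thin version, take summer. At the charges, loss to side product runs at 0.111 /min, faster than loss to double product at 0.00607 /min and forward loss to the isomer of the product at 0.0202 /min. Set the making of first product equal to its loss to side product. [substrate] stands in both rates and cancels, so [first product] = s × [reagent] in this steady state, where s is the balance ratio, the rate constant of the making over that of the side-product step, 0.556.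

Now iterate on [reagent]. Start with [substrate] at its charge and let reagent decay exponentially. Then put the result back: count each reagent used as taking two substrate, one in the making and one in the side product, which gives a lower mean [substrate]. Go round again.

| Round | Mean [substrate] | [reagent] left | First product, s × [reagent] |
|---|---|---|---|
| first | 0.050 M | 0.00258 M | 2.87% |
| second | 0.0406 M | 0.00345 M | 3.83% |
| third | 0.0414 M | 0.00336 M | 3.73% |

Commit to 3.73% for summer.

In the flooded version, take autumn and hold [reagent] at its charge, which makes the steps pseudo-first-order. Substrate then has a half-life of 0.564 min by the making, and first product drains to double product with a half-life of 1.37 min. Both are shorter than the run, and the drain by itself, taken over the whole run, leaves <0.001% of what stood; this version counts no return from the isomer of the product.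

Place the real flasks between these. Spring's reagent charge times s gives 111% of the substrate charged, more than was charged, so the thin version fails at that charge. Noon's drain half-life at the charge, 4.57 min, is shorter than the run. Expect the row to climb with reagent, then fall.

The forecast gave 4.6%, 11.3%, 23%, 4.6% and 0.12%, shape rises, then falls, holding for noon and autumn that “the reagent then drains first product to double product”.

The flasks give 4.40%, 11.3%, 22.6%, 5.86% and 0.137%, shape rises, then falls.

In summer, first product's half-life by the side-product step, at charged concentrations, is 6.3 min, shorter than the 34 min of the forward step to the isomer of the product. It is also short against the run. With summer's reagent at the end at 26.7% of its charge, s gives 3.56%, and summer holds 4.40%, above my 3.73%. With midnight's reagent at the end at 33.9% of its charge, s gives 11.3%, and midnight holds 11.3%.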